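The plan rests on reading the ten-membered ring C1–C10 as an oxy-Cope product: the C6 oxygen (the lactone oxygen of the fused butenolide) lies 1,5 to both the C8–C9 bond and the C1=C10 double bond that later becomes the 1,10-epoxide. A single anionic [3,3] shift of a 1-(2-alkoxyvinyl)-2-isopropenylcyclohexanol therefore cuts C1–C6, joins C8 to C9, opens the cyclohexane into the carbocycle, fixes C8 and the E alkene, and leaves a C6 enolate. The substrate is a cyclohexanol carrying a (Z)-PMB-oxyvinyl group on C6, a trans isopropenyl group on C1 and the C4,C5 cis-diol as its acetonide.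

Key step: step 11

Remark: germacrane numbering (C1–C15) is used for ring and side-chain carbons throughout; on it the target is 1R,4R,5R,6S,8S,10R with an R acyl stereocentre.
Remark: the configurations of carbinol 19 and ketone 22 were checked against the target and need no correction; C4 and C8 are carried unchanged, and C5 is inverted on purpose in step 17.
Remark: compounds 28–33 are carried as epimer mixtures at C7 and C11, which both become sp2 in step 18.
Remark: ethyl 2-(hydroxymethyl)acrylate and (R)-3-bromo-2-hydroxy-2-methylpropanoic acid are assumed to be purchasable.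

**Route**

Step 1
Reactants: 1 3-methylcyclohex-2-en-1-one
Product: 2 (R)-3-methylcyclohex-2-en-1-ol
Conditions: (S)-2-methyl-CBS-oxazaborolidine (10 mol %), catecholborane, toluene, −78 °C; aq. NaOH work-up
Reagents that add atoms: none
Why: Corey–Bakshi–Shibata reduction, in which the oxazaborolidine–borane complex binds the ketone with the alkenyl carbon as the larger group and delivers hydride to one face, should set C6 as R.

Step 2
Reactants: 2 (R)-3-methylcyclohex-2-en-1-ol
Product: 3 (R)-tert-butyldimethyl[(3-methylcyclohex-2-en-1-yl)oxy]silane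
Conditions: TBSCl, imidazole, DMF, 0 → 25 °C
Reagents that add atoms: tert-butyldimethylsilyl chloride CC(C)(C)[Si](C)(C)Cl
Why: Routine silylation of a secondary alcohol gives a bulky allylic ether that steers the next step and keeps O6 distinct from the diol.

Step 3
Reactants: 3 (R)-tert-butyldimethyl[(3-methylcyclohex-2-en-1-yl)oxy]silane
Product: 4 (1R,2S,3R)-3-(tert-butyldimethylsilyloxy)-1-methylcyclohexane-1,2-diol
Conditions: OsO4 (2 mol %), NMO, acetone/H2O, 25 °C
Reagents that add atoms: N-methylmorpholine N-oxide C[N+]1([O-])CCOCC1; water O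
Why: Catalytic syn-dihydroxylation ([3+2] osmylation) should take place on the alkene face anti to the allylic silyloxy group, setting C4 (R) and C5 (S) cis to each other, and the minor all-cis isomer that would lead to the enantiomeric ketone is removed by chromatography at this stage.

Step 4
Reactants: 4 (1R,2S,3R)-3-(tert-butyldimethylsilyloxy)-1-methylcyclohexane-1,2-diol
Product: 5 tert-butyldimethyl{[(3aS,4R,7aR)-2,2,7a-trimethylhexahydro-1,3-benzodioxol-4-yl]oxy}silane
Conditions: 2,2-dimethoxypropane, PPTS (cat.), CH2Cl2, 25 °C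
Reagents that add atoms: 2,2-dimethoxypropane COC(C)(C)OC
Why: Acid-catalysed transketalisation onto the cis-1,2-diol closes the cis-fused dioxolane and masks the tertiary and secondary hydroxyls.

Step 5
Reactants: 5 tert-butyldimethyl{[(3aS,4R,7aR)-2,2,7a-trimethylhexahydro-1,3-benzodioxol-4-yl]oxy}silane
Product: 6 (3aS,4R,7aR)-2,2,7a-trimethylhexahydro-1,3-benzodioxol-4-ol
Conditions: TBAF, THF, 25 °C
Reagents that add atoms: none
Why: Fluoride-driven desilylation (strong Si–F bond) frees the C6 hydroxyl without touching the ketal.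

Step 6
Reactants: 6 (3aS,4R,7aR)-2,2,7a-trimethylhexahydro-1,3-benzodioxol-4-ol
Product: 7 (3aR,7aR)-2,2,7a-trimethyltetrahydro-1,3-benzodioxol-4(3aH)-one
Conditions: Dess–Martin periodinane, NaHCO3, CH2Cl2, 25 °C
Reagents that add atoms: none
Why: Buffered Dess–Martin oxidation gives the C6 ketone, and C5 cannot epimerise because only the cis-fused ketal is free of strain.

Step 7
Reactants: 7 (3aR,7aR)-2,2,7a-trimethyltetrahydro-1,3-benzodioxol-4(3aH)-one; 8 2-bromopropene
Product: 10 (3aR,5R,7aR)-2,2,7a-trimethyl-5-(prop-1-en-2-yl)tetrahydro-1,3-benzodioxol-4(3aH)-one, via lithium enolate 9 (not isolated)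
Conditions: LiN(SiMe3)2 (2.2 equiv), THF/toluene, −78 °C; 8, Pd2(dba)3 (2.5 mol %), [HP(t-Bu)3]BF4 (6 mol %), −78 → 25 °C; AcOH, −78 °C
Reagents that add atoms: none
Why: Palladium-catalysed α-alkenylation of a ketone enolate (oxidative addition of the alkenyl bromide to zerovalent palladium, enolate transmetalation, C–C reductive elimination) follows kinetic deprotonation at the C1 methylene and not at the oxygen-bearing C5–H, and axial protonation of the O5-chelated enolate on the cold quench should place the isopropenyl group equatorial and cis to O5 (C1 R).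

Step 8
Reactants: 11 4-methoxybenzyl alcohol
Product: 15 1-(ethynyloxymethyl)-4-methoxybenzene, via potassium 4-methoxybenzyl oxide 12 (not isolated), via dichlorovinyl ether 13 (not isolated), via lithium alkynyl ether 14 (not isolated)
Conditions: KH, THF, 0 °C; Cl2C=CHCl, −50 → 25 °C; n-BuLi (2.4 equiv), −78 → −40 °C; MeOH, −78 °C
Reagents that add atoms: trichloroethylene ClC=C(Cl)Cl
Why: Addition of the alkoxide to dichloroacetylene formed from trichloroethylene gives the dichlorovinyl ether, which n-BuLi converts by dehydrochlorination and chlorine–lithium exchange into the lithium alkynyl ether, a known one-flask route to 1-alkoxyalkynes, and the product is kept cold because benzyl alkynyl ethers rearrange on heating.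

Step 9
Reactants: 15 1-(ethynyloxymethyl)-4-methoxybenzene
Product: 16 tributyl[(Z)-2-(4-methoxybenzyloxy)ethenyl]stannane
Conditions: Bu3SnH, Et3B (10 mol %), trace air, toluene, −20 → 0 °C
Reagents that add atoms: tributyltin hydride CCCC[SnH](CCCC)CCCC
Why: Radical hydrostannation of the terminal alkoxyalkyne puts tin on the terminal carbon and transfers hydrogen anti to it, so the kinetic (Z)-β-stannyl enol ether should form, the low temperature preventing radical Z/E equilibration.

Step 10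
Reactants: 10 (3aR,5R,7aR)-2,2,7a-trimethyl-5-(prop-1-en-2-yl)tetrahydro-1,3-benzodioxol-4(3aH)-one; 16 tributyl[(Z)-2-(4-methoxybenzyloxy)ethenyl]stannane
Product: 19 (3aS,4R,5R,7aR)-4-[(Z)-2-(4-methoxybenzyloxy)ethenyl]-2,2,7a-trimethyl-5-(prop-1-en-2-yl)hexahydro-1,3-benzodioxol-4-ol, via alkenyllithium 17 (not isolated), via alkenylcerium dichloride 18 (not isolated)
Conditions: 16, n-BuLi, THF, −78 °C; CeCl3 (anhydrous), −78 °C; 10, −78 °C; aq. NaHCO3; Et3N-deactivated silica
Reagents that add atoms: none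
Why: Tin–lithium exchange with retention of alkene geometry and transmetalation to the weakly basic alkenylcerium dichloride allow 1,2-addition to the enolisable ketone, and equatorial attack trans to the equatorial isopropenyl group, on the face away from the axial O4 of the chair, should give the C6 carbinol (R) with OH cis to O5 and the two alkenyl groups trans-diequatorial.

Step 11
Reactants: 19 (3aS,4R,5R,7aR)-4-[(Z)-2-(4-methoxybenzyloxy)ethenyl]-2,2,7a-trimethyl-5-(prop-1-en-2-yl)hexahydro-1,3-benzodioxol-4-ol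
Product: 22 (1(10)E,4R,5R,8S)-4,5-(isopropylidenedioxy)-8-(4-methoxybenzyloxy)-4,10-dimethylcyclodec-1(10)-en-6-one (germacrane ring numbering), via potassium alkoxide 20 (not isolated), via potassium enolate 21 (not isolated)
Conditions: KH, THF (no crown ether), 25 → 60 °C; AcOH, −78 °C
Reagents that add atoms: none
Why: Deprotonation gives potassium alkoxide 20, which undergoes a concerted anionic oxy-Cope [3,3]-sigmatropic shift through a chair six-centre transition state in which C1–C6 breaks while C8–C9 forms, the oxyanion weakening the C1–C6 bond. The closest known reaction type is the anionic oxy-Cope rearrangement of trans-1,2-dialkenylcyclohexanols to (E)-cyclodec-5-enones. The ten-membered ring is not closed by a cyclisation but arises by four-carbon ring expansion of the cyclohexane, the isopropenyl and alkoxyvinyl arms becoming C9–C10 and C7–C8 of the new ring. The new stereocentre C8 (S) is set by chirality transfer from C6 through the chair: the (Z)-enol ether puts the PMB-oxy group pseudo-axial, syn to the axial alkoxide oxygen and bridged to it by the contact potassium ion, so that C9 bonds to the required face of C8, while the equatorial C1–C2 bond gives the E C1=C10 alkene. The selectivity needed is chair over boat, and the trans-diequatorial arrangement of the two alkenyl groups on the ring secures it. Loss of the C8 alkoxide from enolate 21 is held back because potassium chelation keeps the C8–O bond in the enolate plane, and the cold acetic acid quench releases ketone 22.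

Step 12
Reactants: 23 ethyl 2-(hydroxymethyl)prop-2-enoate
Product: 24 ethyl 2-[(tert-butyldiphenylsilyloxy)methyl]prop-2-enoate
Conditions: TBDPSCl, imidazole, CH2Cl2, 0 → 25 °C
Reagents that add atoms: tert-butyldiphenylsilyl chloride CC(C)(C)[Si](Cl)(c1ccccc1)c1ccccc1
Why: Silylation of the primary alcohol installs a group that should survive the later aqueous acid and fall to fluoride.

Step 13
Reactants: 24 ethyl 2-[(tert-butyldiphenylsilyloxy)methyl]prop-2-enoate
Product: 26 ethyl 3-(tert-butyldiphenylsilyloxy)-2-oxopropanoate, via secondary ozonide 25 (not isolated)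
Conditions: O3, CH2Cl2, −78 °C; Me2S, −78 → 25 °C
Reagents that add atoms: ozone [O-][O+]=O
Why: Ozonolysis of the 1,1-disubstituted alkene with reductive work-up removes the methylene carbon and leaves the α-keto ester, a standard route from 2-substituted acrylates.

Step 14
Reactants: 22 (1(10)E,4R,5R,8S)-4,5-(isopropylidenedioxy)-8-(4-methoxybenzyloxy)-4,10-dimethylcyclodec-1(10)-en-6-one; 26 ethyl 3-(tert-butyldiphenylsilyloxy)-2-oxopropanoate
Product: 28 ethyl (1(10)E,4R,5R,8S)-13-(tert-butyldiphenylsilyloxy)-11-hydroxy-4,5-(isopropylidenedioxy)-8-(4-methoxybenzyloxy)-6-oxogermacr-1(10)-en-12-oate (C7/C11 epimers), via lithium enolate 27 (not isolated)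
Conditions: LiN(SiMe3)2 (1.1 equiv), THF, −78 °C; 26, −78 °C; AcOH, −78 °C
Reagents that add atoms: none
Why: Kinetic deprotonation at the C7 methylene (not the oxygen-bearing C5–H) and lithium enolate aldol addition to the very electrophilic ketone carbonyl of the α-keto ester form C7–C11 at a temperature low enough to avoid loss of the C8 alkoxide and retro-aldol cleavage, and the configurations at C7 and C11 need no control.

Step 15
Reactants: 28 ethyl (1(10)E,4R,5R,8S)-13-(tert-butyldiphenylsilyloxy)-11-hydroxy-4,5-(isopropylidenedioxy)-8-(4-methoxybenzyloxy)-6-oxogermacr-1(10)-en-12-oate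
Product: 30 (1(10)E,4R,5S,6S,8S)-13-(tert-butyldiphenylsilyloxy)-11-hydroxy-4,5-(isopropylidenedioxy)-8-(4-methoxybenzyloxy)germacr-1(10)-en-12,6-olide (C7/C11 epimers), via hydroxy ester 29 (not isolated)
Conditions: Zn(BH4)2, Et2O, −30 °C; aq. NH4Cl; PPTS (cat.), CH2Cl2, 25 °C
Reagents that add atoms: none
Why: In this chelation-controlled reduction zinc bridges the C6 carbonyl and O5, hydride adds from the peripheral face anti to C4 and should give the 5,6-anti relationship (C6 S), after which the new hydroxyl lactonises onto the ester (5-exo-trig acyl substitution) while O8 stays blocked as its PMB ether.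

Step 16
Reactants: 30 (1(10)E,4R,5S,6S,8S)-13-(tert-butyldiphenylsilyloxy)-11-hydroxy-4,5-(isopropylidenedioxy)-8-(4-methoxybenzyloxy)germacr-1(10)-en-12,6-olide
Product: 31 (1(10)E,4R,5S,6S,8S)-13-(tert-butyldiphenylsilyloxy)-4,5,11-trihydroxy-8-(4-methoxybenzyloxy)germacr-1(10)-en-12,6-olide
Conditions: AcOH/H2O/THF (3:1:1), 40 °C
Reagents that add atoms: none
Why: Mild acid hydrolysis of the ketal frees the C4/C5 diol while the silyl and PMB ethers, the lactone and the trisubstituted alkene should survive.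

Step 17
Reactants: 31 (1(10)E,4R,5S,6S,8S)-13-(tert-butyldiphenylsilyloxy)-4,5,11-trihydroxy-8-(4-methoxybenzyloxy)germacr-1(10)-en-12,6-olide
Product: 33 (1(10)E,4R,5R,6S,8S)-13-(tert-butyldiphenylsilyloxy)-4,5-epoxy-11-hydroxy-8-(4-methoxybenzyloxy)germacr-1(10)-en-12,6-olide, via C5 mesylate 32 (not isolated)
Conditions: MsCl (1.2 equiv), Et3N, CH2Cl2, −20 °C; DBU, 0 → 25 °C
Reagents that add atoms: none
Why: The only secondary hydroxyl (C5) is sulfonylated and the C4 oxygen then displaces the mesylate in an intramolecular Williamson reaction (3-exo-tet) with inversion at C5, turning the syn-diol into the trans (4R,5R)-epoxide at a stage where the lactone is still saturated and no acidic C–H can compete.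

Step 18
Reactants: 33 (1(10)E,4R,5R,6S,8S)-13-(tert-butyldiphenylsilyloxy)-4,5-epoxy-11-hydroxy-8-(4-methoxybenzyloxy)germacr-1(10)-en-12,6-olide
Product: 34 (1(10)E,4R,5R,6S,8S)-13-(tert-butyldiphenylsilyloxy)-4,5-epoxy-8-(4-methoxybenzyloxy)germacra-1(10),7(11)-dien-12,6-olide
Conditions: methyl N-(triethylammoniosulfonyl)carbamate (Burgess reagent), toluene, 50 °C
Reagents that add atoms: none
Why: Burgess dehydration of the tertiary α-hydroxy lactone (sulfamate ester, syn-elimination through a tight ion pair) should remove H-7 and not a C13 hydrogen, whose bond is deactivated by the adjacent oxygen and shielded by the silyl group, giving the conjugated tetrasubstituted C7=C11 butenolide, erasing the C7/C11 mixture and sparing the epoxide.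

Step 19
Reactants: 34 (1(10)E,4R,5R,6S,8S)-13-(tert-butyldiphenylsilyloxy)-4,5-epoxy-8-(4-methoxybenzyloxy)germacra-1(10),7(11)-dien-12,6-olide
Product: 35 (1(10)E,4R,5R,6S,8S)-13-(tert-butyldiphenylsilyloxy)-4,5-epoxy-8-hydroxygermacra-1(10),7(11)-dien-12,6-olide
Conditions: DDQ, CH2Cl2/pH 7 buffer, 0 °C
Reagents that add atoms: none
Why: Oxidative cleavage of the electron-rich PMB ether by DDQ (hydride abstraction, hydrolysis of the oxocarbenium ion) frees O8 only now, when the fixed butenolide geometry no longer allows the lactone to migrate to O8.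

Step 20
Reactants: 36 (R)-3-bromo-2-hydroxy-2-methylpropanoic acid
Product: 38 (R)-3-chloro-2-hydroxy-2-methylpropanoic acid, via sodium glycidate 37 (not isolated)
Conditions: NaOH (2.2 equiv), H2O, 0 °C; conc. HCl (excess), 0 → 25 °C
Reagents that add atoms: hydrogen chloride Cl
Why: Hydroxide closes the bromohydrin to the glycidate (3-exo-tet) and chloride then opens the protonated epoxide at the unhindered CH2 by SN2, the carboxyl-bearing tertiary carbon being deactivated, so the stereocentre is never touched and stays R.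

Step 21
Reactants: 38 (R)-3-chloro-2-hydroxy-2-methylpropanoic acid
Product: 40 (R)-3-chloro-2-methyl-2-(triethylsilyloxy)propanoic acid, via bis-silyl compound 39 (not isolated)
Conditions: TESOTf (2.3 equiv), 2,6-lutidine, CH2Cl2, −78 → 0 °C; THF/H2O/AcOH, 0 °C
Reagents that add atoms: triethylsilyl triflate CC[Si](CC)(CC)OS(=O)(=O)C(F)(F)F
Why: Silyl triflate silylates both the tertiary hydroxyl and the acid, and selective hydrolysis of the labile silyl ester leaves the tertiary silyl ether that masks the hydroxyl during the coupling.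

Step 22
Reactants: 35 (1(10)E,4R,5R,6S,8S)-13-(tert-butyldiphenylsilyloxy)-4,5-epoxy-8-hydroxygermacra-1(10),7(11)-dien-12,6-olide; 40 (R)-3-chloro-2-methyl-2-(triethylsilyloxy)propanoic acid
Product: 42 (1(10)E,4R,5R,6S,8S)-13-(tert-butyldiphenylsilyloxy)-8-[(R)-3-chloro-2-methyl-2-(triethylsilyloxy)propanoyloxy]-4,5-epoxygermacra-1(10),7(11)-dien-12,6-olide, via mixed anhydride 41 (not isolated)
Conditions: 40, 2,4,6-trichlorobenzoyl chloride, Et3N, THF, 25 °C; 35, DMAP, toluene, 25 °C
Reagents that add atoms: none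
Why: In this Yamaguchi esterification DMAP attacks the less hindered acyl group of the mixed anhydride and the acylpyridinium ion acylates the hindered C8 hydroxyl with retention at C8.

Step 23
Reactants: 42 (1(10)E,4R,5R,6S,8S)-13-(tert-butyldiphenylsilyloxy)-8-[(R)-3-chloro-2-methyl-2-(triethylsilyloxy)propanoyloxy]-4,5-epoxygermacra-1(10),7(11)-dien-12,6-olide
Product: 43 (1(10)E,4R,5R,6S,8S)-8-[(R)-3-chloro-2-hydroxy-2-methylpropanoyloxy]-4,5-epoxy-13-hydroxygermacra-1(10),7(11)-dien-12,6-olide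
Conditions: HF·pyridine, pyridine, THF, 0 → 25 °C
Reagents that add atoms: none
Why: Fluoride cleaves both silyl ethers under buffered, weakly acidic conditions that generate no alkoxide able to close the chlorohydrin and that the epoxide should tolerate.

Step 24
Reactants: 43 (1(10)E,4R,5R,6S,8S)-8-[(R)-3-chloro-2-hydroxy-2-methylpropanoyloxy]-4,5-epoxy-13-hydroxygermacra-1(10),7(11)-dien-12,6-olide
Product: 44 (1(10)E,4R,5R,6S,8S)-13-acetoxy-8-[(R)-3-chloro-2-hydroxy-2-methylpropanoyloxy]-4,5-epoxygermacra-1(10),7(11)-dien-12,6-olide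
Conditions: Ac2O, pyridine, CH2Cl2, 0 °C
Reagents that add atoms: acetic anhydride CC(=O)OC(C)=O
Why: The primary allylic hydroxyl is acetylated while the tertiary α-hydroxy ester stays unreactive in the absence of an acylation catalyst.

Step 25
Reactants: 44 (1(10)E,4R,5R,6S,8S)-13-acetoxy-8-[(R)-3-chloro-2-hydroxy-2-methylpropanoyloxy]-4,5-epoxygermacra-1(10),7(11)-dien-12,6-olide
Product: 45 (1R,4R,5R,6S,8S,10R)-13-acetoxy-8-[(R)-3-chloro-2-hydroxy-2-methylpropanoyloxy]-1,10:4,5-diepoxygermacr-7(11)-en-12,6-olide (CNP0255009.1)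
Conditions: mCPBA, NaHCO3, CH2Cl2, 0 °C
Reagents that add atoms: 3-chloroperoxybenzoic acid O=C(OO)c1cccc(Cl)c1
Why: Prilezhaev epoxidation takes the electron-rich trisubstituted C1=C10 alkene (the butenolide alkene is electron-poor), is stereospecific for the trans-epoxide, and should set 1R,10R by attack on the exposed outer face of the crown conformer in which C14 and C15 are syn.

**Compound list**

1 | 3-methylcyclohex-2-en-1-one | CC1=CC(=O)CCC1 | starting material
2 | (R)-3-methylcyclohex-2-en-1-ol | CC1=C[C@H](O)CCC1 | intermediate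
3 | (R)-tert-butyldimethyl[(3-methylcyclohex-2-en-1-yl)oxy]silane | CC1=C[C@H](O[Si](C)(C)C(C)(C)C)CCC1 | intermediate
4 | (1R,2S,3R)-3-(tert-butyldimethylsilyloxy)-1-methylcyclohexane-1,2-diol | CC(C)(C)[Si](C)(C)O[C@@H]1CCC[C@@](C)(O)[C@H]1O | intermediate
5 | tert-butyldimethyl{[(3aS,4R,7aR)-2,2,7a-trimethylhexahydro-1,3-benzodioxol-4-yl]oxy}silane | CC(C)(C)[Si](C)(C)O[C@@H]1CCC[C@@]2(C)OC(C)(C)O[C@@H]12 | intermediate
6 | (3aS,4R,7aR)-2,2,7a-trimethylhexahydro-1,3-benzodioxol-4-ol | O[C@@H]1CCC[C@@]2(C)OC(C)(C)O[C@@H]12 | intermediate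
7 | (3aR,7aR)-2,2,7a-trimethyltetrahydro-1,3-benzodioxol-4(3aH)-one | O=C1CCC[C@@]2(C)OC(C)(C)O[C@@H]12 | intermediate
8 | 2-bromopropene | CC(Br)=C | starting material
9 | lithium enolate of 7 (O–Li on C6, C1=C6) | [Li]OC1=CCC[C@@]2(C)OC(C)(C)O[C@@H]12 | intermediate (not isolated)
10 | (3aR,5R,7aR)-2,2,7a-trimethyl-5-(prop-1-en-2-yl)tetrahydro-1,3-benzodioxol-4(3aH)-one | C=C(C)[C@H]1CC[C@@]2(C)OC(C)(C)O[C@H]2C1=O | intermediate
11 | 4-methoxybenzyl alcohol | COc1ccc(CO)cc1 | starting material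
12 | potassium 4-methoxybenzyl oxide | [K]OCc1ccc(OC)cc1 | intermediate (not isolated)
13 | 1-{[(E)-1,2-dichloroethenyl]oxymethyl}-4-methoxybenzene | Cl/C=C(/Cl)OCc1ccc(OC)cc1 | intermediate (not isolated)
14 | lithium 2-(4-methoxybenzyloxy)ethynide | [Li]C#COCc1ccc(OC)cc1 | intermediate (not isolated)
15 | 1-(ethynyloxymethyl)-4-methoxybenzene | C#COCc1ccc(OC)cc1 | intermediate
16 | tributyl[(Z)-2-(4-methoxybenzyloxy)ethenyl]stannane | CCCC[Sn](CCCC)(CCCC)/C=C\OCc1ccc(OC)cc1 | intermediate
17 | (Z)-2-(4-methoxybenzyloxy)ethenyllithium | [Li]/C=C\OCc1ccc(OC)cc1 | intermediate (not isolated)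
18 | dichloro[(Z)-2-(4-methoxybenzyloxy)ethenyl]cerium | Cl[Ce](Cl)/C=C\OCc1ccc(OC)cc1 | intermediate (not isolated)
19 | (3aS,4R,5R,7aR)-4-[(Z)-2-(4-methoxybenzyloxy)ethenyl]-2,2,7a-trimethyl-5-(prop-1-en-2-yl)hexahydro-1,3-benzodioxol-4-ol (1R,4R,5S,6R in germacrane numbering) | C=C(C)[C@H]1CC[C@@]2(C)OC(C)(C)O[C@H]2[C@]1(O)/C=C\OCc1ccc(OC)cc1 | intermediate
20 | potassium alkoxide of 19 | C=C(C)[C@H]1CC[C@@]2(C)OC(C)(C)O[C@H]2[C@]1(O[K])/C=C\OCc1ccc(OC)cc1 | intermediate (not isolated)
21 | potassium enolate of 22 (O–K on C6, C6=C7, oxygen cis to C8) | [K]O/C1=C\[C@@H](OCc2ccc(OC)cc2)C/C(C)=C/CC[C@@]2(C)OC(C)(C)O[C@@H]12 | intermediate (not isolated)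
22 | (1(10)E,4R,5R,8S)-4,5-(isopropylidenedioxy)-8-(4-methoxybenzyloxy)-4,10-dimethylcyclodec-1(10)-en-6-one (germacrane ring numbering) | O=C1C[C@@H](OCc2ccc(OC)cc2)C/C(C)=C/CC[C@@]2(C)OC(C)(C)O[C@@H]12 | intermediate
23 | ethyl 2-(hydroxymethyl)prop-2-enoate | C=C(CO)C(=O)OCC | starting material
24 | ethyl 2-[(tert-butyldiphenylsilyloxy)methyl]prop-2-enoate | C=C(CO[Si](c1ccccc1)(c1ccccc1)C(C)(C)C)C(=O)OCC | intermediate
25 | ethyl 3-[(tert-butyldiphenylsilyloxy)methyl]-1,2,4-trioxolane-3-carboxylate | CCOC(=O)C1(CO[Si](c2ccccc2)(c2ccccc2)C(C)(C)C)OCOO1 | intermediate (not isolated)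
26 | ethyl 3-(tert-butyldiphenylsilyloxy)-2-oxopropanoate | CCOC(=O)C(=O)CO[Si](c1ccccc1)(c1ccccc1)C(C)(C)C | intermediate
27 | lithium enolate of 22 (O–Li on C6, C6=C7) | [Li]OC1=C[C@@H](OCc2ccc(OC)cc2)C/C(C)=C/CC[C@@]2(C)OC(C)(C)O[C@@H]12 | intermediate (not isolated)
28 | ethyl (1(10)E,4R,5R,8S)-13-(tert-butyldiphenylsilyloxy)-11-hydroxy-4,5-(isopropylidenedioxy)-8-(4-methoxybenzyloxy)-6-oxogermacr-1(10)-en-12-oate (C7/C11 epimers) | CCOC(=O)C(O)(CO[Si](c1ccccc1)(c1ccccc1)C(C)(C)C)C1[C@@H](OCc2ccc(OC)cc2)C/C(C)=C/CC[C@@]2(C)OC(C)(C)O[C@H]2C1=O | intermediate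
29 | ethyl (1(10)E,4R,5S,6S,8S)-13-(tert-butyldiphenylsilyloxy)-6,11-dihydroxy-4,5-(isopropylidenedioxy)-8-(4-methoxybenzyloxy)germacr-1(10)-en-12-oate (C7/C11 epimers) | CCOC(=O)C(O)(CO[Si](c1ccccc1)(c1ccccc1)C(C)(C)C)C1[C@@H](OCc2ccc(OC)cc2)C/C(C)=C/CC[C@@]2(C)OC(C)(C)O[C@H]2[C@H]1O | intermediate (not isolated)
30 | (1(10)E,4R,5S,6S,8S)-13-(tert-butyldiphenylsilyloxy)-11-hydroxy-4,5-(isopropylidenedioxy)-8-(4-methoxybenzyloxy)germacr-1(10)-en-12,6-olide (C7/C11 epimers) | CC(C)(C)[Si](c1ccccc1)(c1ccccc1)OCC1(O)C2[C@@H](OCc3ccc(OC)cc3)C/C(C)=C/CC[C@@]3(C)OC(C)(C)O[C@H]3[C@H]2OC1=O | intermediate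
31 | (1(10)E,4R,5S,6S,8S)-13-(tert-butyldiphenylsilyloxy)-4,5,11-trihydroxy-8-(4-methoxybenzyloxy)germacr-1(10)-en-12,6-olide (C7/C11 epimers) | CC(C)(C)[Si](c1ccccc1)(c1ccccc1)OCC1(O)C2[C@@H](OCc3ccc(OC)cc3)C/C(C)=C/CC[C@@](C)(O)[C@@H](O)[C@H]2OC1=O | intermediate
32 | 5-O-methanesulfonate of 31 | CC(C)(C)[Si](c1ccccc1)(c1ccccc1)OCC1(O)C2[C@@H](OCc3ccc(OC)cc3)C/C(C)=C/CC[C@@](C)(O)[C@@H](OS(C)(=O)=O)[C@H]2OC1=O | intermediate (not isolated)
33 | (1(10)E,4R,5R,6S,8S)-13-(tert-butyldiphenylsilyloxy)-4,5-epoxy-11-hydroxy-8-(4-methoxybenzyloxy)germacr-1(10)-en-12,6-olide (C7/C11 epimers) | CC(C)(C)[Si](c1ccccc1)(c1ccccc1)OCC1(O)C2[C@@H](OCc3ccc(OC)cc3)C/C(C)=C/CC[C@@]3(C)O[C@@H]3[C@H]2OC1=O | intermediate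
34 | (1(10)E,4R,5R,6S,8S)-13-(tert-butyldiphenylsilyloxy)-4,5-epoxy-8-(4-methoxybenzyloxy)germacra-1(10),7(11)-dien-12,6-olide | CC(C)(C)[Si](c1ccccc1)(c1ccccc1)OCC1=C2[C@@H](OCc3ccc(OC)cc3)C/C(C)=C/CC[C@@]3(C)O[C@@H]3[C@H]2OC1=O | intermediate
35 | (1(10)E,4R,5R,6S,8S)-13-(tert-butyldiphenylsilyloxy)-4,5-epoxy-8-hydroxygermacra-1(10),7(11)-dien-12,6-olide | CC(C)(C)[Si](c1ccccc1)(c1ccccc1)OCC1=C2[C@@H](O)C/C(C)=C/CC[C@@]3(C)O[C@@H]3[C@H]2OC1=O | intermediate
36 | (R)-3-bromo-2-hydroxy-2-methylpropanoic acid | OC(=O)[C@@](C)(O)CBr | starting material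
37 | sodium (S)-2-methyloxirane-2-carboxylate | [Na+].[O-]C(=O)[C@@]1(C)OC1 | intermediate (not isolated)
38 | (R)-3-chloro-2-hydroxy-2-methylpropanoic acid | OC(=O)[C@@](C)(O)CCl | intermediate
39 | triethylsilyl (R)-3-chloro-2-methyl-2-(triethylsilyloxy)propanoate | CC[Si](CC)(CC)OC(=O)[C@@](C)(O[Si](CC)(CC)CC)CCl | intermediate (not isolated)
40 | (R)-3-chloro-2-methyl-2-(triethylsilyloxy)propanoic acid | OC(=O)[C@@](C)(O[Si](CC)(CC)CC)CCl | intermediate
41 | (R)-3-chloro-2-methyl-2-(triethylsilyloxy)propanoic 2,4,6-trichlorobenzoic anhydride | O=C(OC(=O)[C@@](C)(O[Si](CC)(CC)CC)CCl)c1c(Cl)cc(Cl)cc1Cl | intermediate (not isolated)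
42 | (1(10)E,4R,5R,6S,8S)-13-(tert-butyldiphenylsilyloxy)-8-[(R)-3-chloro-2-methyl-2-(triethylsilyloxy)propanoyloxy]-4,5-epoxygermacra-1(10),7(11)-dien-12,6-olide | CC(C)(C)[Si](c1ccccc1)(c1ccccc1)OCC1=C2[C@@H](OC(=O)[C@@](C)(O[Si](CC)(CC)CC)CCl)C/C(C)=C/CC[C@@]3(C)O[C@@H]3[C@H]2OC1=O | intermediate
43 | (1(10)E,4R,5R,6S,8S)-8-[(R)-3-chloro-2-hydroxy-2-methylpropanoyloxy]-4,5-epoxy-13-hydroxygermacra-1(10),7(11)-dien-12,6-olide | OCC1=C2[C@@H](OC(=O)[C@@](C)(O)CCl)C/C(C)=C/CC[C@@]3(C)O[C@@H]3[C@H]2OC1=O | intermediate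
44 | (1(10)E,4R,5R,6S,8S)-13-acetoxy-8-[(R)-3-chloro-2-hydroxy-2-methylpropanoyloxy]-4,5-epoxygermacra-1(10),7(11)-dien-12,6-olide | CC(=O)OCC1=C2[C@@H](OC(=O)[C@@](C)(O)CCl)C/C(C)=C/CC[C@@]3(C)O[C@@H]3[C@H]2OC1=O | intermediate
45 | (1R,4R,5R,6S,8S,10R)-13-acetoxy-8-[(R)-3-chloro-2-hydroxy-2-methylpropanoyloxy]-1,10:4,5-diepoxygermacr-7(11)-en-12,6-olide (CNP0255009.1) | CC(=O)OCC1=C2[C@@H](OC(=O)[C@@](C)(O)CCl)C[C@@]3(C)O[C@@H]3CC[C@@]3(C)O[C@@H]3[C@H]2OC1=O | target

**Step count and risks**

Total step count: 25.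
Longest linear sequence: 19 steps (steps 1–7, 10, 11, 14–19, 22–25, from 3-methylcyclohex-2-en-1-one).

The three steps most likely to fail:

1. Step 11 (oxy-Cope ring expansion). The (Z)-alkoxy group must sit pseudo-axial, which slows the shift, and at the temperature then needed the β-alkoxy potassium enolate may expel 4-methoxybenzyl oxide. The fallback is the neutral thermal variant, in which no enolate is formed. It sets out from carbinol 19: N-(trimethylsilyl)imidazole in CH2Cl2 would give the trimethylsilyl ether F1. Heating F1 in degassed decalin at about 200–220 °C in a base-washed sealed tube should pass through the same chair and give the ten-membered trimethylsilyl enol ether F2. TBAF buffered with AcOH in THF at −20 °C would cleave the silyl enol ether, and the route is rejoined at ketone 22.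

2. Step 18 (dehydration to the butenolide). Proton loss may occur from C13 instead of C7, or elimination may stall in a C11 epimer that has no hydrogen syn to the leaving group. The fallback moves the elimination to a stage where H-7 is acidic. It sets out from aldol adduct 28: MsCl/Et3N and then DBU would cause E1cB loss of the C11 oxygen and give the alkylidene keto ester F3 as an E/Z mixture, whose isomers can be interconverted by irradiation. Luche reduction (NaBH4, CeCl3·7H2O, MeOH, −78 °C) of the Z isomer, with lactonisation in the flask, would give the butenolide acetonide F4. AcOH/H2O/THF would free the butenolide diol F5. MsCl/Et3N would give its C5 mesylate F6, which DBU at 0 °C should close, rejoining the route at butenolide 34.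

3. Step 15 (C6 reduction). Facial selectivity of hydride delivery may be poor in the flexible ten-membered ring. The fallback corrects C6 by an invertive lactonisation in place of substrate control. It sets out from aldol adduct 28: reduction from the other face (for example with the non-chelating LiBH(s-Bu)3) gives the 6-epi hydroxy lactone F7. LiOH in THF/H2O would open it to the lithium hydroxy carboxylate F8, and cold acidification with AcOH gives the hydroxy acid F9. Mitsunobu lactonisation (PPh3, DIAD, toluene, 0 °C) should then close the ring with inversion at C6 and rejoin the route at lactone 30.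

**Further compounds**

F1 | step 11 | trimethylsilyl ether of carbinol 19 | C=C(C)[C@H]1CC[C@@]2(C)OC(C)(C)O[C@H]2[C@]1(O[Si](C)(C)C)/C=C\OCc1ccc(OC)cc1
F2 | step 11 | ten-membered trimethylsilyl enol ether (O–Si on C6, C6=C7) | C[Si](C)(C)O/C1=C\[C@@H](OCc2ccc(OC)cc2)C/C(C)=C/CC[C@@]2(C)OC(C)(C)O[C@@H]12
F3 | step 18 | ethyl (1(10)E,4R,5R,8S)-13-(tert-butyldiphenylsilyloxy)-4,5-(isopropylidenedioxy)-8-(4-methoxybenzyloxy)-6-oxogermacra-1(10),7(11)-dien-12-oate (E/Z at C7=C11) | CCOC(=O)C(CO[Si](c1ccccc1)(c1ccccc1)C(C)(C)C)=C1[C@@H](OCc2ccc(OC)cc2)C/C(C)=C/CC[C@@]2(C)OC(C)(C)O[C@H]2C1=O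
F4 | step 18 | (1(10)E,4R,5S,6S,8S)-13-(tert-butyldiphenylsilyloxy)-4,5-(isopropylidenedioxy)-8-(4-methoxybenzyloxy)germacra-1(10),7(11)-dien-12,6-olide | CC(C)(C)[Si](c1ccccc1)(c1ccccc1)OCC1=C2[C@@H](OCc3ccc(OC)cc3)C/C(C)=C/CC[C@@]3(C)OC(C)(C)O[C@H]3[C@H]2OC1=O
F5 | step 18 | (1(10)E,4R,5S,6S,8S)-13-(tert-butyldiphenylsilyloxy)-4,5-dihydroxy-8-(4-methoxybenzyloxy)germacra-1(10),7(11)-dien-12,6-olide | CC(C)(C)[Si](c1ccccc1)(c1ccccc1)OCC1=C2[C@@H](OCc3ccc(OC)cc3)C/C(C)=C/CC[C@@](C)(O)[C@@H](O)[C@H]2OC1=O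
F6 | step 18 | 5-O-methanesulfonate of F5 | CC(C)(C)[Si](c1ccccc1)(c1ccccc1)OCC1=C2[C@@H](OCc3ccc(OC)cc3)C/C(C)=C/CC[C@@](C)(O)[C@@H](OS(C)(=O)=O)[C@H]2OC1=O
F7 | step 15 | 6-epi hydroxy lactone (6R epimer of 30) | CC(C)(C)[Si](c1ccccc1)(c1ccccc1)OCC1(O)C2[C@@H](OCc3ccc(OC)cc3)C/C(C)=C/CC[C@@]3(C)OC(C)(C)O[C@H]3[C@@H]2OC1=O
F8 | step 15 | lithium 6-epi hydroxy carboxylate | [Li+].[O-]C(=O)C(O)(CO[Si](c1ccccc1)(c1ccccc1)C(C)(C)C)C1[C@@H](OCc2ccc(OC)cc2)C/C(C)=C/CC[C@@]2(C)OC(C)(C)O[C@H]2[C@@H]1O
F9 | step 15 | 6-epi hydroxy acid | OC(=O)C(O)(CO[Si](c1ccccc1)(c1ccccc1)C(C)(C)C)C1[C@@H](OCc2ccc(OC)cc2)C/C(C)=C/CC[C@@]2(C)OC(C)(C)O[C@H]2[C@@H]1O
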